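(The runs are calculated with made-up constants; scatter was added.)

At early times in the north run, substrate fell with a time constant near 6.28 min, while target barely showed. In the west run, target was still climbing at 80.0 min, a time longer than that. So I treated the fast step as at balance. From 50.0 min on, west substrate stayed near 10% while target rose from 41% to 50%. I therefore reckoned with a single pool: everything not yet target, substrate and unseen forms together.

| setting | west | north | flask |
|---|---|---|---|
| substrate | 0.10 M | 0.067 M | 0.10 M |
| partner | 2.5 equiv | 2.5 equiv | 2.50 equiv |
| remark | the very flask that is asked about, followed so far | run made earlier |  |
| time |  |  | 2.5 h |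

- west (time / min: target / %, substrate / %): 10.0: 18, 26; 30.0: 34, 16; 50.0: 41, 11; 80.0: 48, 12; 120: 49, 11; 150: 50, 10
- north (time / min: target / %, substrate / %): 0.200: 0, 96; 0.667: 0, 88; 1.00: 0, 85; 2.00: 5, 73; 2.50: 1, 66; 3.00: 3, 62

(standard deviation of a reading: 2 percentage points)

- target that was removed still counts
- additions bring no volume worth counting

- cedar: at 2.5 h add partner, 50.0% of the amount charged, then wait 50 min
- alder: at 2.5 h add substrate, 50.0% of the amount charged, then wait 50 min
- elm: at 2.5 h take out 90% of the target then present, then wait 50 min
- birch: change nothing and wait 50 min more

- target, in percent of the substrate first charged, at 2.5 h
- the remedy with the largest gain of target, or "none" below 2 percentage points (cedar / alder / elm / birch / none)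
- target present, with what was taken out counted in, in percent of the substrate first charged, after cedar
- target present, with what was taken out counted in, in percent of the substrate first charged, after alder

Why did the west flask stop with 50.0% in the pool? One partner per target accounts for 20.0% of the partner charged. The readings did not exclude a balance, but I bet that partner was lost by a route of its own.

What does a lot of partner buy, then? If partner dies at its own pace, each lot shrinks the pool by a set factor. The west readings gave 2.77 L mol⁻¹ for the take-down, the natural logarithm of pool before over pool after, per concentration of partner charged.

So I expected about 50% now. By my reckoning, the 0.125 M of partner in cedar gained 15 percentage points and gave 64.6%. The west readings showed 41% of their 50% by 50.0 min, a time equal to the wait, so I took the wait as long enough for that dose. Alder, elm and birch add no partner, so I expected no gain from them, and alder staying near 50%.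

The forecast gave 50%, chose elm, and put cedar at 52% and alder at 67%: “My best reading is a reversible chain”. We differed on the choice and on the totals for cedar and alder.

The flask gave 48.7%. The best remedy was cedar, with a gain of 15 points, reaching 63.8%; alder reached 48.8%.

    substrate ⇌ intermediate (K = 2.46, k = 0.143 min⁻¹)
    partner → decomposed reagent (k = 0.0371 min⁻¹)
    substrate ⇌ side product (K = 1.15, k = 0.0270 min⁻¹)
    partner + intermediate → target (k = 0.277 L mol⁻¹ min⁻¹)

This flask, charged with 2.50 equiv of partner, held 0.115% of that partner and 11.1% of its substrate at 150 min; partner was the limiting reagent. A neighbour flask charged with 0.620 equiv of partner got 0.0620 M, and from a full pool the take-down reckoned 15.8% target. That neighbour held 45.2% as intermediate and 15.4% as target at 150 min.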